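**Retrosynthetic overview**
1. Target ⇐ amine-catalysed α-methylenation of a C7 acetaldehyde arm ⇐ ozonolysis of a C7 allyl group; the carboxylic acid is carried unprotected.
2. C4–O ester bond and C4 stereocentre ⇐ γ-acyloxy transfer from the side-chain diacyl peroxide to the silyl dienol ether of the bicyclic enone (proposed new step).
3. Allyl keto acid ⇐ α'-allylation and one-carbon homologation (Wittig, hydrolysis, oxidation) at the saturated ketone of (S)-Wieland–Miescher ketone.
4. (S)-Wieland–Miescher ketone ⇐ prolinamide-catalysed desymmetrising aldol condensation of the achiral triketone from 2-methylcyclohexane-1,3-dione and methyl vinyl ketone. Ring B (the carboxyl-bearing ring) is the bought dione ring; ring A (the enone ring) is closed here and the first stereocentre (C8a) is set.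
5. Side-chain peroxide ⇐ acid ⇐ cross metathesis with methacrolein ⇐ Cu-catalysed asymmetric SN2' methylation of (E)-1-bromohept-2-ene.

Locants follow the naphthalene names: C1 carries CO2H, C4 the ester oxygen, C4a=C5–C6(=O) is the enone, C7 carries the three-carbon unit, C8a the methyl.

Assumption: compounds 1, 2, 10 and 13 are bought; all are achiral, and chiral material enters only as catalysts or ligands.

**Step 1**
Reactants: 1 2-methylcyclohexane-1,3-dione; 2 methyl vinyl ketone (but-3-en-2-one)
Product: 4 (S)-Wieland–Miescher ketone [(8aS)-8a-methyl-3,4,8,8a-tetrahydronaphthalene-1,6(2H,7H)-dione], via triketone 3 (not isolated)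
Conditions: Et3N (1 mol%), neat, rt, 12 h; then (S)-N-[(Sa)-2'-(tosylamino)-1,1'-binaphthalen-2-yl]pyrrolidine-2-carboxamide (2 mol%), PhCO2H (2.5 mol%), neat, rt, 4 d; one recrystallisation
Reagents that add atoms: none
Why: Base-catalysed Michael addition gives the achiral triketone, and the prolinamide then runs a Hajos–Parrish–Eder–Sauer–Wiechert aldol condensation (Robinson annulation) in which the enamine of the methyl ketone, held by the amide and sulfonamide N–H hydrogen bonds, attacks one of the two enantiotopic ring carbonyls and sets the quaternary C8a as S (about 94% ee expected, >99% ee after crystallisation).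

**Step 2**
Reactants: 4 (S)-Wieland–Miescher ketone
Product: 5 (4aS)-5-(methoxymethylidene)-4a-methyl-4,4a,5,6,7,8-hexahydronaphthalen-2(3H)-one (E/Z mixture)
Conditions: MeOCH2PPh3Cl (3.0 equiv), KN(SiMe3)2 (2.9 equiv), THF, 0 °C to rt
Reagents that add atoms: (methoxymethyl)triphenylphosphonium chloride, COC[P+](c1ccccc1)(c1ccccc1)c1ccccc1.[Cl-]
Why: Wittig olefination is selective for the saturated ketone because the enone is the less electrophilic carbonyl and is held as its dienolate by the excess basic ylide; no stereocentre is formed and the E/Z ratio does not matter.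

**Step 3**
Reactants: 5 (4aS)-5-(methoxymethylidene)-4a-methyl-4,4a,5,6,7,8-hexahydronaphthalen-2(3H)-one
Product: 7 (1S,8aR)-8a-methyl-6-oxo-1,2,3,4,6,7,8,8a-octahydronaphthalene-1-carboxylic acid, via aldehyde 6 (not isolated)
Conditions: 2 M HCl, THF, rt, 12 h; then NaH2PO4, 2-methylbut-2-ene, NaClO2, t-BuOH/H2O, 0 °C to rt
Reagents that add atoms: water (O); sodium chlorite ([Na+].[O-]Cl=O)
Why: Enol ether hydrolysis protonates C1 from the face opposite the angular methyl and equilibrates the aldehyde to the equatorial 1S epimer (formyl cis to the methyl), any deconjugated enone returns to conjugation, and Pinnick oxidation then gives the acid without touching the enone or the α-stereocentre.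

**Step 4**
Reactants: 7 (1S,8aR)-8a-methyl-6-oxo-1,2,3,4,6,7,8,8a-octahydronaphthalene-1-carboxylic acid
Product: 8 (1S,7R,8aR)-8a-methyl-6-oxo-7-(prop-2-en-1-yl)-1,2,3,4,6,7,8,8a-octahydronaphthalene-1-carboxylic acid
Conditions: LiN(i-Pr)2 (2.2 equiv), THF, −78 °C; allyl bromide (1.2 equiv), DMPU, −78 to −30 °C; 1 M HCl work-up
Reagents that add atoms: allyl bromide, C=CCBr
Why: Kinetic deprotonation of the lithium carboxylate gives the cross-conjugated α'-enolate (dianion), and its alkylation takes place at C7 anti to the pseudo-axial angular methyl to give the equatorial 7R allyl epimer, which is also the thermodynamic one.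

**Step 5**
Reactants: 8 (1S,7R,8aR)-8a-methyl-6-oxo-7-(prop-2-en-1-yl)-1,2,3,4,6,7,8,8a-octahydronaphthalene-1-carboxylic acid
Product: 9 tert-butyldimethylsilyl (1S,7R,8aR)-6-[(tert-butyldimethylsilyl)oxy]-8a-methyl-7-(prop-2-en-1-yl)-1,2,3,7,8,8a-hexahydronaphthalene-1-carboxylate
Conditions: TBSOTf (2.4 equiv), Et3N (4 equiv), CH2Cl2, 0 °C to rt; cold NaHCO3 wash, pentane; used crude
Reagents that add atoms: tert-butyldimethylsilyl trifluoromethanesulfonate, CC(C)(C)[Si](C)(C)OS(=O)(=O)C(F)(F)F
Why: Soft enolisation with a silyl triflate and an amine gives the thermodynamic linear (heteroannular) silyl dienol ether C6(OSi)=C5–C4a=C4, as with steroidal 4-en-3-ones, and silylates the acid at the same time; the stereocentres at C1, C7 and C8a are untouched.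

**Step 6**
Reactants: 10 (E)-hept-2-en-1-ol
Product: 11 (E)-1-bromohept-2-ene
Conditions: PBr3 (0.4 equiv), Et2O, −10 °C
Reagents that add atoms: phosphorus tribromide, BrP(Br)Br
Why: SN2 bromination of the primary allylic alcohol at low temperature keeps the E geometry and gives the substrate for allylic substitution.

**Step 7**
Reactants: 11 (E)-1-bromohept-2-ene
Product: 12 (R)-3-methylhept-1-ene
Conditions: MeMgBr (1.2 equiv), CuBr·SMe2 (1 mol%), (RP)-1-[(R)-α-(dimethylamino)-2-(diphenylphosphino)benzyl]-2-(diphenylphosphino)ferrocene (1.1 mol%), CH2Cl2, −75 °C; kept as a concentrated CH2Cl2 solution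
Reagents that add atoms: methylmagnesium bromide, C[Mg]Br
Why: Copper-catalysed asymmetric allylic alkylation (SN2' with a Grignard reagent) puts the methyl group on C3 under control of the chiral ferrocenyl diphosphine and gives the branched alkene as the R enantiomer (about 92% ee expected; the mirror-image ligand is used if the first run shows the opposite sense).

**Step 8**
Reactants: 12 (R)-3-methylhept-1-ene; 13 methacrolein (2-methylprop-2-enal, 3 equiv)
Product: 14 (2E,4R)-2,4-dimethyloct-2-enal
Conditions: second-generation Hoveyda–Grubbs catalyst [RuCl2(=CH-C6H4-2-O-i-Pr)(H2IMes)] (5 mol%), 1,4-benzoquinone (10 mol%), CH2Cl2, 40 °C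
Reagents that add atoms: none
Why: Olefin cross metathesis between the hindered terminal alkene and excess methacrolein gives the trisubstituted enal with thermodynamic E geometry, and benzoquinone suppresses ruthenium hydride isomerisation at the allylic stereocentre.

**Step 9**
Reactants: 14 (2E,4R)-2,4-dimethyloct-2-enal
Product: 15 (2E,4R)-2,4-dimethyloct-2-enoic acid
Conditions: NaClO2, NaH2PO4, 2-methylbut-2-ene, t-BuOH/H2O, 0 °C to rt
Reagents that add atoms: sodium chlorite, [Na+].[O-]Cl=O
Why: Pinnick oxidation converts the enal into the acid without touching the alkene or the γ-stereocentre.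

**Step 10**
Reactants: 15 (2E,4R)-2,4-dimethyloct-2-enoic acid (2 equiv)
Product: 17 bis[(2E,4R)-2,4-dimethyloct-2-enoyl] peroxide, via peroxy acid 16 (not isolated)
Conditions: DCC (1.0 equiv per acid), H2O2 (0.5 equiv, ethereal), Et2O, −10 to 0 °C; stored cold in solution
Reagents that add atoms: hydrogen peroxide, OO
Why: Carbodiimide activation of the acid and acylation of hydrogen peroxide, first to the peroxy acid and then to the symmetric diacyl peroxide, is the standard carbodiimide route to diacyl peroxides, and the sp2-bound carboxyl groups make this peroxide about as robust as an aroyl peroxide.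

**Step 11**
Reactants: 9 tert-butyldimethylsilyl (1S,7R,8aR)-6-[(tert-butyldimethylsilyl)oxy]-8a-methyl-7-(prop-2-en-1-yl)-1,2,3,7,8,8a-hexahydronaphthalene-1-carboxylate; 17 bis[(2E,4R)-2,4-dimethyloct-2-enoyl] peroxide (1.1 equiv)
Product: 19 (1S,4R,7R,8aR)-4-{[(2E,4R)-2,4-dimethyloct-2-enoyl]oxy}-8a-methyl-6-oxo-7-(prop-2-en-1-yl)-1,2,3,4,6,7,8,8a-octahydronaphthalene-1-carboxylic acid, via silyl ester 18 (not isolated)
Conditions: Me3SiNTf2 (5 mol%), 2,6-di-tert-butyl-4-methylpyridine (10 mol%), CH2Cl2, −40 to 0 °C; then AcOH/THF/H2O (3:1:1), rt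
Reagents that add atoms: none
Why: Proposed new method: vinylogous acyloxy transfer from a diacyl peroxide to a silyl dienol ether, in which the terminal diene carbon C4 (largest HOMO coefficient) attacks the O–O σ* orbital of the peroxide (activated at a carbonyl oxygen by the silyl triflimide) in an SN2 reaction at oxygen, the expelled carboxylate takes the silyl group from the silyloxocarbenium ion and so regenerates the silyl Lewis acid, and attack is axial on the face of the angular methyl (as in the 6β-hydroxylation and 6β-halogenation of steroidal 3,5-dienol ethers) to give the 4R ester; the closest known reactions are the Rubottom-type γ-hydroxylation of silyl dienol ethers with peracids or dioxiranes and the α-benzoyloxylation of enamines and enolates with dibenzoyl peroxide.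

**Step 12**
Reactants: 19 (1S,4R,7R,8aR)-4-{[(2E,4R)-2,4-dimethyloct-2-enoyl]oxy}-8a-methyl-6-oxo-7-(prop-2-en-1-yl)-1,2,3,4,6,7,8,8a-octahydronaphthalene-1-carboxylic acid
Product: 21 (1S,4R,7S,8aR)-4-{[(2E,4R)-2,4-dimethyloct-2-enoyl]oxy}-8a-methyl-6-oxo-7-(3-oxoprop-1-en-2-yl)-1,2,3,4,6,7,8,8a-octahydronaphthalene-1-carboxylic acid, via aldehyde 20 (not isolated)
Conditions: O3, CH2Cl2/MeOH (4:1), Sudan Red 7B, −78 °C; Me2S, −78 °C to rt; evaporate; then 37% aq. HCHO (1.5 equiv), pyrrolidine (20 mol%), EtCO2H (20 mol%), i-PrOH, 45 °C, 1 h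
Reagents that add atoms: ozone ([O-][O+]=O); formaldehyde (C=O)
Why: Ozone cleaves only the electron-rich terminal alkene (the dye shows the end point before the conjugated alkenes react), and the aldehyde then undergoes amine-catalysed Mannich condensation with formaldehyde and elimination (α-methylenation) to the 2-substituted acrolein, with C7 staying in, or equilibrating to, its equatorial configuration α to the ketone (descriptor S in 20 and 21).

**Compound list**
1 | 2-methylcyclohexane-1,3-dione | CC1C(=O)CCCC1=O | starting material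
2 | methyl vinyl ketone (but-3-en-2-one) | CC(=O)C=C | starting material
3 | 2-methyl-2-(3-oxobutyl)cyclohexane-1,3-dione | CC(=O)CCC1(C)C(=O)CCCC1=O | intermediate
4 | (8aS)-8a-methyl-3,4,8,8a-tetrahydronaphthalene-1,6(2H,7H)-dione, (S)-Wieland–Miescher ketone | O=C1CC[C@@]2(C)C(=C1)CCCC2=O | intermediate
5 | (4aS)-5-(methoxymethylidene)-4a-methyl-4,4a,5,6,7,8-hexahydronaphthalen-2(3H)-one, E/Z mixture | O=C1CC[C@@]2(C)C(=C1)CCCC2=COC | intermediate
6 | (1S,8aR)-8a-methyl-6-oxo-1,2,3,4,6,7,8,8a-octahydronaphthalene-1-carbaldehyde | O=C1CC[C@@]2(C)C(=C1)CCC[C@@H]2C=O | intermediate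
7 | (1S,8aR)-8a-methyl-6-oxo-1,2,3,4,6,7,8,8a-octahydronaphthalene-1-carboxylic acid | O=C1CC[C@@]2(C)C(=C1)CCC[C@@H]2C(=O)O | intermediate
8 | (1S,7R,8aR)-8a-methyl-6-oxo-7-(prop-2-en-1-yl)-1,2,3,4,6,7,8,8a-octahydronaphthalene-1-carboxylic acid | C=CC[C@@H]1C[C@@]2(C)C(=CC1=O)CCC[C@@H]2C(=O)O | intermediate
9 | tert-butyldimethylsilyl (1S,7R,8aR)-6-[(tert-butyldimethylsilyl)oxy]-8a-methyl-7-(prop-2-en-1-yl)-1,2,3,7,8,8a-hexahydronaphthalene-1-carboxylate | C=CC[C@@H]1C[C@@]2(C)C(=CCC[C@@H]2C(=O)O[Si](C)(C)C(C)(C)C)C=C1O[Si](C)(C)C(C)(C)C | intermediate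
10 | (E)-hept-2-en-1-ol | CCCC/C=C/CO | starting material
11 | (E)-1-bromohept-2-ene | CCCC/C=C/CBr | intermediate
12 | (R)-3-methylhept-1-ene | C=C[C@H](C)CCCC | intermediate
13 | methacrolein (2-methylprop-2-enal) | CC(=C)C=O | starting material
14 | (2E,4R)-2,4-dimethyloct-2-enal | O=C/C(C)=C/[C@H](C)CCCC | intermediate
15 | (2E,4R)-2,4-dimethyloct-2-enoic acid | OC(=O)/C(C)=C/[C@H](C)CCCC | intermediate
16 | (2E,4R)-2,4-dimethyloct-2-eneperoxoic acid | OOC(=O)/C(C)=C/[C@H](C)CCCC | intermediate
17 | bis[(2E,4R)-2,4-dimethyloct-2-enoyl] peroxide | O=C(OOC(=O)/C(C)=C/[C@H](C)CCCC)/C(C)=C/[C@H](C)CCCC | intermediate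
18 | tert-butyldimethylsilyl (1S,4R,7R,8aR)-4-{[(2E,4R)-2,4-dimethyloct-2-enoyl]oxy}-8a-methyl-6-oxo-7-(prop-2-en-1-yl)-1,2,3,4,6,7,8,8a-octahydronaphthalene-1-carboxylate | C=CC[C@@H]1C[C@@]2(C)C(=CC1=O)[C@H](OC(=O)/C(C)=C/[C@H](C)CCCC)CC[C@@H]2C(=O)O[Si](C)(C)C(C)(C)C | intermediate
19 | (1S,4R,7R,8aR)-4-{[(2E,4R)-2,4-dimethyloct-2-enoyl]oxy}-8a-methyl-6-oxo-7-(prop-2-en-1-yl)-1,2,3,4,6,7,8,8a-octahydronaphthalene-1-carboxylic acid | C=CC[C@@H]1C[C@@]2(C)C(=CC1=O)[C@H](OC(=O)/C(C)=C/[C@H](C)CCCC)CC[C@@H]2C(=O)O | intermediate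
20 | (1S,4R,7S,8aR)-4-{[(2E,4R)-2,4-dimethyloct-2-enoyl]oxy}-8a-methyl-6-oxo-7-(2-oxoethyl)-1,2,3,4,6,7,8,8a-octahydronaphthalene-1-carboxylic acid | O=CC[C@@H]1C[C@@]2(C)C(=CC1=O)[C@H](OC(=O)/C(C)=C/[C@H](C)CCCC)CC[C@@H]2C(=O)O | intermediate
21 | (1S,4R,7S,8aR)-4-{[(2E,4R)-2,4-dimethyloct-2-enoyl]oxy}-8a-methyl-6-oxo-7-(3-oxoprop-1-en-2-yl)-1,2,3,4,6,7,8,8a-octahydronaphthalene-1-carboxylic acid | C=C(C=O)[C@@H]1C[C@@]2(C)C(=CC1=O)[C@H](OC(=O)/C(C)=C/[C@H](C)CCCC)CC[C@@H]2C(=O)O | target

**Step count and risks**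
Total step count: 12 (steps 1, 3, 10, 11 and 12 each run through one compound that is not isolated).
Longest linear sequence: 7 steps (1, 2, 3, 4, 5, 11, 12; the side-chain line 6, 7, 8, 9, 10, 11, 12 is equally long).

The three steps most likely to fail:

Step 11 (the proposed new acyloxy transfer). The risks are attack at C5 instead of C4, a poor 4β:4α ratio with the bulky peroxide, or Lewis-acid decomposition of the peroxide. The fallback sets out from 9 and uses known chemistry. Vinylogous Rubottom oxidation with dimethyldioxirane (acetone/CH2Cl2, −40 °C, neutral work-up), which gives the axial alcohol with steroidal dienol ethers, affords tert-butyldimethylsilyl (1S,4R,7R,8aR)-4-hydroxy-8a-methyl-6-oxo-7-(prop-2-en-1-yl)-1,2,3,4,6,7,8,8a-octahydronaphthalene-1-carboxylate F1. Yamaguchi esterification of this alcohol with acid 15 (2,4,6-trichlorobenzoyl chloride, Et3N, then DMAP, toluene) gives the silyl ester 18; the silyl ester is kept on until then so that the cis-disposed C1 carboxyl cannot lactonise onto the C4 hydroxyl. The AcOH/THF/H2O treatment of step 11 then brings the route back at 19.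

Step 12 (end game). The risks are over-ozonolysis of the conjugated alkenes and amine-induced migration of the new double bond into conjugation with the C6 ketone. The fallback sets out from 19. Dihydroxylation of the terminal alkene with OsO4 (2 mol%) and N-methylmorpholine N-oxide (acetone/H2O), which leaves the electron-poor alkenes alone, gives (1S,4R,7S,8aR)-7-(2,3-dihydroxypropyl)-4-{[(2E,4R)-2,4-dimethyloct-2-enoyl]oxy}-8a-methyl-6-oxo-1,2,3,4,6,7,8,8a-octahydronaphthalene-1-carboxylic acid F2. NaIO4 cleavage gives aldehyde 20, this time isolated. A stoichiometric Mannich reaction with dimethyl(methylidene)ammonium iodide and Et3N in CH2Cl2 gives (1S,4R,7S,8aR)-7-[1-(dimethylamino)-3-oxopropan-2-yl]-4-{[(2E,4R)-2,4-dimethyloct-2-enoyl]oxy}-8a-methyl-6-oxo-1,2,3,4,6,7,8,8a-octahydronaphthalene-1-carboxylic acid F3, which loses dimethylamine at rt. The route comes back at 21 without a secondary-amine catalyst ever being warmed with the product.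

Step 2 (chemoselective Wittig on the diketone). The risks are enolisation of the hindered saturated ketone and attack at the enone. The fallback sets out from 4. Methylenation with Ph3P=CH2 (Ph3PCH3Br, KOt-Bu, toluene), which is expected to be selective for the saturated ketone, gives (4aR)-4a-methyl-5-methylidene-4,4a,5,6,7,8-hexahydronaphthalen-2(3H)-one F4. Excess 9-borabicyclo[3.3.1]nonane (THF, rt to 60 °C) hydroborates the exocyclic alkene from the face opposite the angular methyl and also reduces the enone carbonyl; NaOH/H2O2 then gives [(1S,8aR)-6-hydroxy-8a-methyl-1,2,3,4,6,7,8,8a-octahydronaphthalen-1-yl]methanol F5. Oxidation of both carbinols with CrO3/H2SO4 in acetone brings the route back at 7.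

**Further compounds**
F1 | step 11 | tert-butyldimethylsilyl (1S,4R,7R,8aR)-4-hydroxy-8a-methyl-6-oxo-7-(prop-2-en-1-yl)-1,2,3,4,6,7,8,8a-octahydronaphthalene-1-carboxylate | C=CC[C@@H]1C[C@@]2(C)C(=CC1=O)[C@H](O)CC[C@@H]2C(=O)O[Si](C)(C)C(C)(C)C
F2 | step 12 | (1S,4R,7S,8aR)-7-(2,3-dihydroxypropyl)-4-{[(2E,4R)-2,4-dimethyloct-2-enoyl]oxy}-8a-methyl-6-oxo-1,2,3,4,6,7,8,8a-octahydronaphthalene-1-carboxylic acid (carbinol epimers) | OCC(O)C[C@@H]1C[C@@]2(C)C(=CC1=O)[C@H](OC(=O)/C(C)=C/[C@H](C)CCCC)CC[C@@H]2C(=O)O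
F3 | step 12 | (1S,4R,7S,8aR)-7-[1-(dimethylamino)-3-oxopropan-2-yl]-4-{[(2E,4R)-2,4-dimethyloct-2-enoyl]oxy}-8a-methyl-6-oxo-1,2,3,4,6,7,8,8a-octahydronaphthalene-1-carboxylic acid (side-chain epimers) | CN(C)CC(C=O)[C@@H]1C[C@@]2(C)C(=CC1=O)[C@H](OC(=O)/C(C)=C/[C@H](C)CCCC)CC[C@@H]2C(=O)O
F4 | step 2 | (4aR)-4a-methyl-5-methylidene-4,4a,5,6,7,8-hexahydronaphthalen-2(3H)-one | O=C1CC[C@@]2(C)C(=C1)CCCC2=C
F5 | step 2 | [(1S,8aR)-6-hydroxy-8a-methyl-1,2,3,4,6,7,8,8a-octahydronaphthalen-1-yl]methanol (C6 epimers) | OC1CC[C@@]2(C)C(=C1)CCC[C@@H]2CO
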